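The constants in hand were the held gas, 85 mM, and a rate I read from oak.

- oak: electrophile 2 M; solid base 1.2 equiv; gas 85 mM (held); run made earlier
- flask: electrophile 1.0 M; solid base 1.20 equiv; gas 85 mM (held); time 10 d

- oak (time / d: electrophile / %, target / %): 0.833: 93.0, 4.6; 1.67: 88.8, 10.5; 2.50: 86.0, 14.0; 3.00: 83.5, 16.8

(each reading ± 1 percentage point)

- at the start none of the gas is in solution
- at the start none of the solid base is in solution
- a reading or a percentage of target counts all its forms, free or not
- the earlier runs do not show how much of nucleophile is bound; that part of a forecast is a guess
- no earlier run changes the charge of solid base; that part of a forecast is a guess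

* part of the electrophile that has reacted at 10 d
* share of the unused nucleophile that is free and not bound as protonated nucleophile, at 10 d

Oak made target at 0.110 M/d up to its first reading and at 0.112 M/d on average up to its last. I called the second figure the feed F, the molar amount of target made per day. With a scatter of 1 percentage point, oak could not separate a steady feed from first-order decay, so the choice was mine.

I saw two possible slowings. The first was the lower charge: if the rate followed electrophile, this flask would start at half of oak's rate. But none of the gas is in solution at the start, and oak's electrophile far exceeded the gas level, so I assumed that the entry of gas was the rate-limiting step while the electrophile stood high, which gives a factor of 1. The second was a tail of unknown size as the electrophile thinned.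

At F, this flask's charge of electrophile lasts τ = 8.93 d, shorter than the run, so with the tail I expected a conversion somewhat below full. Oak told me nothing about fr.

The forecast gave 45 % for c, assuming that “the held gas and excess solid base buffer the nucleophile at a steady level”, and 50 % for fr, which it called a guess.

This flask gave c = 91.2 % and fr = 5.39 %.

    gas ⇌ nucleophile, rate k1*(csat - [nucleophile]) (kL = 0.00210 /min)
    crystals ⇌ target, rate k2*(cs2 - [target]) while solid is left; crystals form when [target] > cs2 (solubility = 0.760 M, k = 0.0350 /min)
    electrophile + nucleophile → acid set free + target (k = 0.00720 /M/min)
    nucleophile + acid set free ⇌ protonated nucleophile, settled at all times (K = 94000 /M)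
    solid base ⇌ free base, rate k5*(cs5 - [free base]) while solid is left; crystals form when [free base] > cs5 (solubility = 0.390 M, k = 1.80 × 10⁻⁴ /min)
    acid set free + free base ⇌ salt of the base (K = 28000 /M, k = 0.0150 /M/min)

The half-life of nucleophile by its step with electrophile alone, the other concentrations as charged, was 0.067 d, short beside the 10 d run. In this flask at 5.00 d, F gives 56.0 %, and 52.6 % had reacted. In the neighbour flask with 1.7 M of electrophile, F gives 65.9 % at 10 d, and that flask reached 66.6 %.

Readings and results come from a simulation for an exercise, and the scatter is random.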